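The biflavonoid is cut at flavone ring B, which is built de novo: C2'–C3' and C4'–C5' form when methyl coumalate reacts with 4,6-bis(benzyloxy)-2-methoxybenzofuran, a cyclic ketene acetal made from 3,5-bis(benzyloxy)phenol. Cycloaddition, loss of CO2 and ring-opening aromatisation deliver in one operation the 1,3,4-pattern of ring B (ester carbon at C1', biaryl bond at C3', methoxy at C4') and release only the phenol ortho to the biaryl bond, the future O1 of the isoflavone. The exploited feature is thus the C1'/C3'/C4' substitution of ring B together with the C8–C8a–O1 array of isoflavone ring A. Both pyranone rings are then annulated conventionally and four benzyl ethers are removed last.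

Key step: step 4

Assumption: the target carries no axial descriptor, so the tri-ortho-substituted biaryl axis is treated as configurationally undefined and no atroposelective step is planned.

Step 1
Reactants: 1 3,5-bis(benzyloxy)phenol; 2 ethyl glyoxylate
Product: 4 ethyl 2-[2,4-bis(benzyloxy)-6-hydroxyphenyl]-2-hydroxyacetate (racemic), via bromomagnesium phenoxide 3 (not isolated)
Conditions: EtMgBr (1.0 equiv), Et2O–PhMe, 0 °C; then 2 (1.1 equiv), 0 → 23 °C; aq NH4Cl
Reagents that add atoms: none
Why: Ortho-specific Friedel–Crafts hydroxyalkylation of a magnesium phenoxide: the divalent magnesium of 3 binds the aldehyde of 2 and delivers it through a six-membered chelate to one of the two equivalent ortho carbons, so the para carbon between the benzyloxy groups is avoided; the benzyl ethers are already in place, so no base-mediated benzylation of a C3-acidic lactone is needed later, and the racemic carbinol centre is deleted in step 2.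

Step 2
Reactants: 4 ethyl 2-[2,4-bis(benzyloxy)-6-hydroxyphenyl]-2-hydroxyacetate
Product: 6 4,6-bis(benzyloxy)-1-benzofuran-2(3H)-one, via arylacetate 5 (not isolated)
Conditions: Et3SiH, TFA, CH2Cl2, 0 °C; then PPTS (cat.), PhMe, 110 °C
Reagents that add atoms: none
Why: Ionic hydrogenation followed by lactonisation: the benzylic hydroxyl lies ortho/para to three oxygen donors, so acid ionises it to a stabilised benzylic cation that takes hydride from the silane to give 5, and acid-catalysed attack of the ortho phenol on the ester (5-exo-trig) then closes the benzofuranone; aryl benzyl ethers tolerate brief cold TFA and PPTS.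

Step 3
Reactants: 6 4,6-bis(benzyloxy)-1-benzofuran-2(3H)-one
Product: 8 4,6-bis(benzyloxy)-2-methoxy-1-benzofuran, via potassium enolate 7 (not isolated)
Conditions: KN(SiMe3)2, 18-crown-6, THF, −78 °C; then MeOTf, −78 → 0 °C; basic work-up
Reagents that add atoms: methyl trifluoromethanesulfonate, COS(=O)(=O)C(F)(F)F
Why: Enolate O-alkylation to a ketene acetal: the crown-ether-separated potassium enolate 7 is a 2-benzofuranolate with its charge largely on oxygen, and the hard electrophile should attack oxygen because this gives the aromatic benzofuran directly; the product is acid-labile, so it is isolated under basic conditions and used at once.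

Step 4
Reactants: 8 4,6-bis(benzyloxy)-2-methoxy-1-benzofuran; 9 methyl coumalate (methyl 2-oxo-2H-pyran-5-carboxylate)
Product: 12 methyl 3-[2,4-bis(benzyloxy)-6-hydroxyphenyl]-4-methoxybenzoate, via bridged lactone 10 (not isolated), via dihydrodibenzofuran 11 (not isolated)
Conditions: 9 (1.5 equiv), iPr2NEt (1.5 equiv), PhMe, 130 °C, sealed tube; then DBU, 23 °C
Reagents that add atoms: none
Why: Proposed new method: the nucleophilic C3 of the cyclic ketene acetal 8 bonds to the electrophilic C6 of pyrone 9 and the acetal carbon C2 then bonds to pyrone C3, an inverse-electron-demand Diels–Alder reaction (asynchronous or stepwise through an oxocarbenium–dienolate zwitterion) that closes the new six-membered carbocycle in a [4+2] mode and gives bridged lactone 10. Cycloreversion with loss of CO2 gives the cis-fused dihydrodibenzofuran 11, and base-mediated anti elimination of the ring-fusion hydrogen together with the ring aryloxide opens the furan and aromatises flavone ring B. The closest known reaction type is the thermal reaction of methyl coumalate with acyclic ketene acetals and enol ethers, which gives para-alkoxybenzoates after loss of CO2 and an alcohol; a ketene acetal embedded in a benzofuran, with ring-opening aromatisation, has not been shown. No stereocentre survives, and the cis ring fusion of 11 only serves to place the ring-fusion C–H anti to the ring C–O bond and syn to the methoxy group. Two selectivities are needed: the regiochemistry (aryl meta and methoxy para to the ester) follows from the polarity match of benzofuran C3 with pyrone C6, and expulsion of aryloxide instead of methoxide is secured by the lower pKa of the phenol, by the anti relationship just described and by the basic medium, which keeps the methoxy oxygen unprotonated and buffers the released phenol.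

Step 5
Reactants: 13 1-(2,4,6-trihydroxyphenyl)ethan-1-one
Product: 14 1-[2,4-bis(benzyloxy)-6-hydroxyphenyl]ethan-1-one
Conditions: BnBr (2.1 equiv), K2CO3, DMF, 23 °C
Reagents that add atoms: benzyl bromide, BrCc1ccccc1
Why: Williamson ether synthesis: the 4-hydroxyl and one of the two equivalent ortho hydroxyls are benzylated, while the remaining ortho hydroxyl is held in a hydrogen bond to the acetyl group and stays free, which is the known selective dibenzylation of this ketone.

Step 6
Reactants: 12 methyl 3-[2,4-bis(benzyloxy)-6-hydroxyphenyl]-4-methoxybenzoate; 14 1-[2,4-bis(benzyloxy)-6-hydroxyphenyl]ethan-1-one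
Product: 16 5,7-bis(benzyloxy)-2-{3-[2,4-bis(benzyloxy)-6-hydroxyphenyl]-4-methoxyphenyl}-4H-chromen-4-one, via diketone 15 (not isolated)
Conditions: LiN(SiMe3)2 (5 equiv), THF, −78 → 23 °C; then AcOH, NaOAc, 110 °C
Reagents that add atoms: none
Why: Crossed Claisen condensation followed by cyclodehydration: excess base turns 12 into its inert lithium phenoxide and 14 into its phenoxide–enolate dianion, whose methyl ketone enolate is acylated by the unhindered methyl ester to give diketone 15, and in buffered acetic acid the ortho hydroxyl of the acetophenone-derived ring adds to the distal carbonyl (6-exo-trig) and water is lost to close the flavone pyranone; benzyl ethers survive NaOAc/AcOH.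

Step 7
Reactants: 16 5,7-bis(benzyloxy)-2-{3-[2,4-bis(benzyloxy)-6-hydroxyphenyl]-4-methoxyphenyl}-4H-chromen-4-one
Product: 18 4,6-bis(benzyloxy)-3-{5-[5,7-bis(benzyloxy)-4-oxo-4H-chromen-2-yl]-2-methoxyphenyl}-2-hydroxybenzaldehyde, via hydroxymethylphenol 17 (not isolated)
Conditions: MgCl2, Et3N, (CH2O)n, THF, 70 °C
Reagents that add atoms: formaldehyde (as paraformaldehyde), C=O
Why: Casnati–Skattebøl ortho-formylation: the magnesium phenoxide of 16 delivers formaldehyde within a chelate to the only free ortho carbon to give 17, whose magnesium alkoxide is oxidised by a second formaldehyde through Oppenauer-type hydride transfer; the para carbon between the two benzyloxy groups is not reached by this intramolecular delivery, and the flavone and the ethers are inert to MgCl2/Et3N.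

Step 8
Reactants: 18 4,6-bis(benzyloxy)-3-{5-[5,7-bis(benzyloxy)-4-oxo-4H-chromen-2-yl]-2-methoxyphenyl}-2-hydroxybenzaldehyde; 19 (4-methoxybenzyl)magnesium chloride
Product: 20 5,7-bis(benzyloxy)-2-(3-{4,6-bis(benzyloxy)-2-hydroxy-3-[1-hydroxy-2-(4-methoxyphenyl)ethyl]phenyl}-4-methoxyphenyl)-4H-chromen-4-one (racemic)
Conditions: 19 (2.2 equiv), THF, −78 → 0 °C; aq NH4Cl
Reagents that add atoms: none
Why: Grignard 1,2-addition: the first equivalent of 19 forms the magnesium phenoxide and the second adds to the chelated aldehyde, which at low temperature is far more electrophilic than the doubly vinylogous ester carbonyl of the 5,7-dialkoxyflavone; the carbinol forms as a racemate, is acid-labile and is taken on crude, and its stereocentre is removed in step 9.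

Step 9
Reactants: 20 5,7-bis(benzyloxy)-2-(3-{4,6-bis(benzyloxy)-2-hydroxy-3-[1-hydroxy-2-(4-methoxyphenyl)ethyl]phenyl}-4-methoxyphenyl)-4H-chromen-4-one
Product: 21 5,7-bis(benzyloxy)-2-(3-{4,6-bis(benzyloxy)-2-hydroxy-3-[(4-methoxyphenyl)acetyl]phenyl}-4-methoxyphenyl)-4H-chromen-4-one
Conditions: MnO2 (activated, excess), CH2Cl2, 23 °C
Reagents that add atoms: none
Why: Benzylic alcohol oxidation: MnO2 should oxidise the electron-rich ortho-hydroxybenzylic carbinol to the ketone, as it does salicyl alcohols, and stop there because the phenol becomes locked in a hydrogen bond to the new carbonyl; the flavone and the ethers are untouched.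

Step 10
Reactants: 21 5,7-bis(benzyloxy)-2-(3-{4,6-bis(benzyloxy)-2-hydroxy-3-[(4-methoxyphenyl)acetyl]phenyl}-4-methoxyphenyl)-4H-chromen-4-one
Product: 23 5,7-bis(benzyloxy)-8-{5-[5,7-bis(benzyloxy)-4-oxo-4H-chromen-2-yl]-2-methoxyphenyl}-3-(4-methoxyphenyl)-4H-chromen-4-one, via enaminone 22 (not isolated)
Conditions: Me2NCH(OMe)2, PhMe, 90 °C
Reagents that add atoms: N,N-dimethylformamide dimethyl acetal, COC(OC)N(C)C
Why: Enaminone condensation and cyclisation: the acetal condenses at the doubly activated methylene of 21 to give enaminone 22, and the only free hydroxyl, the one released in step 4, adds to the enamine carbon and expels dimethylamine (6-endo-trig addition–elimination) to close the isoflavone pyranone, with C2 supplied by the reagent.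

Step 11
Reactants: 23 5,7-bis(benzyloxy)-8-{5-[5,7-bis(benzyloxy)-4-oxo-4H-chromen-2-yl]-2-methoxyphenyl}-3-(4-methoxyphenyl)-4H-chromen-4-one
Product: 24 5,7-dihydroxy-8-[5-(5,7-dihydroxy-4-oxo-4H-chromen-2-yl)-2-methoxyphenyl]-3-(4-methoxyphenyl)-4H-chromen-4-one (target)
Conditions: H2 (1 atm), Pd/C (palladium on carbon), THF–MeOH, 23 °C
Reagents that add atoms: none
Why: Catalytic hydrogenolysis: the four aryl benzyl ethers should be cleaved under one atmosphere of hydrogen, while the two aryl methyl ethers and the conjugated pyranone double bonds of both chromenones are expected to persist if the reaction is stopped at full debenzylation.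

Compound list
1 | 3,5-bis(benzyloxy)phenol | Oc1cc(OCc2ccccc2)cc(OCc2ccccc2)c1 | starting material
2 | ethyl glyoxylate | CCOC(=O)C=O | starting material
3 | bromomagnesium 3,5-bis(benzyloxy)phenoxide | Br[Mg]Oc1cc(OCc2ccccc2)cc(OCc2ccccc2)c1 | intermediate (not isolated)
4 | ethyl 2-[2,4-bis(benzyloxy)-6-hydroxyphenyl]-2-hydroxyacetate (racemic) | CCOC(=O)C(O)c1c(O)cc(OCc2ccccc2)cc1OCc1ccccc1 | intermediate
5 | ethyl 2-[2,4-bis(benzyloxy)-6-hydroxyphenyl]acetate | CCOC(=O)Cc1c(O)cc(OCc2ccccc2)cc1OCc1ccccc1 | intermediate (not isolated)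
6 | 4,6-bis(benzyloxy)-1-benzofuran-2(3H)-one | O=C1Cc2c(OCc3ccccc3)cc(OCc3ccccc3)cc2O1 | intermediate
7 | potassium 4,6-bis(benzyloxy)-1-benzofuran-2-olate | [K+].[O-]c1cc2c(OCc3ccccc3)cc(OCc3ccccc3)cc2o1 | intermediate (not isolated)
8 | 4,6-bis(benzyloxy)-2-methoxy-1-benzofuran | COc1cc2c(OCc3ccccc3)cc(OCc3ccccc3)cc2o1 | intermediate
9 | methyl coumalate (methyl 2-oxo-2H-pyran-5-carboxylate) | COC(=O)C1=COC(=O)C=C1 | starting material
10 | bridged lactone cycloadduct: methyl 3-oxo-2-oxabicyclo[2.2.2]oct-5-ene-6-carboxylate fused at C7–C8 to the 4,6-bis(benzyloxy)-2-methoxy-2,3-dihydrobenzofuran (racemic, endo/exo not specified) | O=C1OC2C(C(=O)OC)=CC1C3(OC)Oc4cc(OCc5ccccc5)cc(OCc5ccccc5)c4C23 | intermediate (not isolated)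
11 | methyl 7,9-bis(benzyloxy)-4a-methoxy-4a,9b-dihydrodibenzo[b,d]furan-2-carboxylate (cis-fused, racemic; one enantiomer drawn) | COC(=O)C1=C[C@@H]2[C@](OC)(C=C1)Oc3cc(OCc4ccccc4)cc(OCc4ccccc4)c23 | intermediate (not isolated)
12 | methyl 3-[2,4-bis(benzyloxy)-6-hydroxyphenyl]-4-methoxybenzoate | COC(=O)c1ccc(OC)c(c1)-c1c(O)cc(OCc2ccccc2)cc1OCc1ccccc1 | intermediate
13 | 1-(2,4,6-trihydroxyphenyl)ethan-1-one | CC(=O)c1c(O)cc(O)cc1O | starting material
14 | 1-[2,4-bis(benzyloxy)-6-hydroxyphenyl]ethan-1-one | CC(=O)c1c(O)cc(OCc2ccccc2)cc1OCc1ccccc1 | intermediate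
15 | 1-[2,4-bis(benzyloxy)-6-hydroxyphenyl]-3-{3-[2,4-bis(benzyloxy)-6-hydroxyphenyl]-4-methoxyphenyl}propane-1,3-dione | COc1ccc(cc1-c1c(O)cc(OCc2ccccc2)cc1OCc1ccccc1)C(=O)CC(=O)c1c(O)cc(OCc2ccccc2)cc1OCc1ccccc1 | intermediate (not isolated)
16 | 5,7-bis(benzyloxy)-2-{3-[2,4-bis(benzyloxy)-6-hydroxyphenyl]-4-methoxyphenyl}-4H-chromen-4-one | COc1ccc(cc1-c1c(O)cc(OCc2ccccc2)cc1OCc1ccccc1)-c1cc(=O)c2c(OCc3ccccc3)cc(OCc3ccccc3)cc2o1 | intermediate
17 | 5,7-bis(benzyloxy)-2-{3-[4,6-bis(benzyloxy)-2-hydroxy-3-(hydroxymethyl)phenyl]-4-methoxyphenyl}-4H-chromen-4-one (present as its magnesium salt) | COc1ccc(cc1-c1c(O)c(CO)c(OCc2ccccc2)cc1OCc1ccccc1)-c1cc(=O)c2c(OCc3ccccc3)cc(OCc3ccccc3)cc2o1 | intermediate (not isolated)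
18 | 4,6-bis(benzyloxy)-3-{5-[5,7-bis(benzyloxy)-4-oxo-4H-chromen-2-yl]-2-methoxyphenyl}-2-hydroxybenzaldehyde | COc1ccc(cc1-c1c(O)c(C=O)c(OCc2ccccc2)cc1OCc1ccccc1)-c1cc(=O)c2c(OCc3ccccc3)cc(OCc3ccccc3)cc2o1 | intermediate
19 | (4-methoxybenzyl)magnesium chloride | COc1ccc(C[Mg]Cl)cc1 | starting material
20 | 5,7-bis(benzyloxy)-2-(3-{4,6-bis(benzyloxy)-2-hydroxy-3-[1-hydroxy-2-(4-methoxyphenyl)ethyl]phenyl}-4-methoxyphenyl)-4H-chromen-4-one (racemic) | COc1ccc(CC(O)c2c(O)c(-c3cc(ccc3OC)-c3cc(=O)c4c(OCc5ccccc5)cc(OCc5ccccc5)cc4o3)c(OCc3ccccc3)cc2OCc2ccccc2)cc1 | intermediate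
21 | 5,7-bis(benzyloxy)-2-(3-{4,6-bis(benzyloxy)-2-hydroxy-3-[(4-methoxyphenyl)acetyl]phenyl}-4-methoxyphenyl)-4H-chromen-4-one | COc1ccc(CC(=O)c2c(O)c(-c3cc(ccc3OC)-c3cc(=O)c4c(OCc5ccccc5)cc(OCc5ccccc5)cc4o3)c(OCc3ccccc3)cc2OCc2ccccc2)cc1 | intermediate
22 | 5,7-bis(benzyloxy)-2-(3-{4,6-bis(benzyloxy)-3-[3-(dimethylamino)-2-(4-methoxyphenyl)prop-2-enoyl]-2-hydroxyphenyl}-4-methoxyphenyl)-4H-chromen-4-one (alkene geometry not specified) | COc1ccc(cc1)C(=CN(C)C)C(=O)c1c(O)c(-c2cc(ccc2OC)-c2cc(=O)c3c(OCc4ccccc4)cc(OCc4ccccc4)cc3o2)c(OCc2ccccc2)cc1OCc1ccccc1 | intermediate (not isolated)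
23 | 5,7-bis(benzyloxy)-8-{5-[5,7-bis(benzyloxy)-4-oxo-4H-chromen-2-yl]-2-methoxyphenyl}-3-(4-methoxyphenyl)-4H-chromen-4-one | COc1ccc(cc1)-c1coc2c(-c3cc(ccc3OC)-c3cc(=O)c4c(OCc5ccccc5)cc(OCc5ccccc5)cc4o3)c(OCc3ccccc3)cc(OCc3ccccc3)c2c1=O | intermediate
24 | 5,7-dihydroxy-8-[5-(5,7-dihydroxy-4-oxo-4H-chromen-2-yl)-2-methoxyphenyl]-3-(4-methoxyphenyl)-4H-chromen-4-one | COc1ccc(-c2coc3c(-c4cc(-c5cc(=O)c6c(O)cc(O)cc6o5)ccc4OC)c(O)cc(O)c3c2=O)cc1 | target

Total step count: 11. Longest linear sequence: 10 steps (steps 1–4 and 6–11, from 1 to 24); step 5 is a one-step branch.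

Steps most likely to fail

Step 4. The first C–C bond may form without ring closure, since proton loss from the zwitterion would rearomatise the benzofuran and leave a C3-alkylated product. Alternatively, aromatisation may expel methanol instead of the aryloxide and close a dibenzofuran. The fallback uses known chemistry and sets out from 1. Amine-catalysed ortho-bromination (NBS, cat. iPr2NH, CH2Cl2, 0 °C; both ortho positions are equivalent) should give 2-bromo-3,5-bis(benzyloxy)phenol F1. Suzuki–Miyaura coupling of F1 with commercial [2-methoxy-5-(methoxycarbonyl)phenyl]boronic acid (COC(=O)c1ccc(OC)c(c1)B(O)O; Pd(OAc)2, SPhos, K3PO4, PhMe–H2O, 90 °C) should then give 12, where the route is rejoined. The hydroxyl ortho to bromine ends ortho to the biaryl bond, so the future O1 stays distinguished.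

Step 3. Methylation may occur at C3 of the ambident enolate instead of at oxygen, or the acid-labile ketene acetal may hydrolyse back to the lactone during isolation. The fallback sets out from 6. Trimethyloxonium tetrafluoroborate in CH2Cl2 should methylate the carbonyl oxygen of the neutral lactone, where carbon is not nucleophilic, to give 4,6-bis(benzyloxy)-2-methoxy-3H-1-benzofuran-1-ium tetrafluoroborate F2. NaOMe in MeOH should convert it into the cyclic orthoester 4,6-bis(benzyloxy)-2,2-dimethoxy-2,3-dihydro-1-benzofuran F3. Heating F3 with catalytic Al(OtBu)3 should eliminate methanol (the classical orthoester route to ketene acetals) and return to the route at 8.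

Step 8. The benzylic Grignard reagent may add competitively to the flavone carbonyl if the phenoxide-deactivated, doubly ortho-substituted aldehyde reacts only on warming, and the carbinol may dehydrate to a stilbene. The fallback sets out from 18. Protection of the phenol (NaH, MOMCl, THF, 0 °C) should give 4,6-bis(benzyloxy)-3-{5-[5,7-bis(benzyloxy)-4-oxo-4H-chromen-2-yl]-2-methoxyphenyl}-2-(methoxymethoxy)benzaldehyde F4, whose aldehyde is no longer deactivated and should take up 19 at −78 °C. This should give 5,7-bis(benzyloxy)-2-(3-{4,6-bis(benzyloxy)-3-[1-hydroxy-2-(4-methoxyphenyl)ethyl]-2-(methoxymethoxy)phenyl}-4-methoxyphenyl)-4H-chromen-4-one F5. Oxidation with Dess–Martin periodinane (NaHCO3, CH2Cl2) should give 5,7-bis(benzyloxy)-2-(3-{4,6-bis(benzyloxy)-3-[(4-methoxyphenyl)acetyl]-2-(methoxymethoxy)phenyl}-4-methoxyphenyl)-4H-chromen-4-one F6. Removal of the acetal ortho to the ketone (HCl, MeOH–THF, 40 °C) should then return to the route at 21.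

Further compounds
F1 | step 4 | 2-bromo-3,5-bis(benzyloxy)phenol | Oc1cc(OCc2ccccc2)cc(OCc2ccccc2)c1Br
F2 | step 3 | 4,6-bis(benzyloxy)-2-methoxy-3H-1-benzofuran-1-ium tetrafluoroborate | C[O+]=C1Cc2c(OCc3ccccc3)cc(OCc3ccccc3)cc2O1.F[B-](F)(F)F
F3 | step 3 | 4,6-bis(benzyloxy)-2,2-dimethoxy-2,3-dihydro-1-benzofuran | COC1(OC)Cc2c(OCc3ccccc3)cc(OCc3ccccc3)cc2O1
F4 | step 8 | 4,6-bis(benzyloxy)-3-{5-[5,7-bis(benzyloxy)-4-oxo-4H-chromen-2-yl]-2-methoxyphenyl}-2-(methoxymethoxy)benzaldehyde | COCOc1c(C=O)c(OCc2ccccc2)cc(OCc2ccccc2)c1-c1cc(ccc1OC)-c1cc(=O)c2c(OCc3ccccc3)cc(OCc3ccccc3)cc2o1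
F5 | step 8 | 5,7-bis(benzyloxy)-2-(3-{4,6-bis(benzyloxy)-3-[1-hydroxy-2-(4-methoxyphenyl)ethyl]-2-(methoxymethoxy)phenyl}-4-methoxyphenyl)-4H-chromen-4-one (racemic) | COCOc1c(C(O)Cc2ccc(OC)cc2)c(OCc2ccccc2)cc(OCc2ccccc2)c1-c1cc(ccc1OC)-c1cc(=O)c2c(OCc3ccccc3)cc(OCc3ccccc3)cc2o1
F6 | step 8 | 5,7-bis(benzyloxy)-2-(3-{4,6-bis(benzyloxy)-3-[(4-methoxyphenyl)acetyl]-2-(methoxymethoxy)phenyl}-4-methoxyphenyl)-4H-chromen-4-one | COCOc1c(C(=O)Cc2ccc(OC)cc2)c(OCc2ccccc2)cc(OCc2ccccc2)c1-c1cc(ccc1OC)-c1cc(=O)c2c(OCc3ccccc3)cc(OCc3ccccc3)cc2o1
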